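**Assumption:** cembrane numbering is used for locants (ring C1–C14, lactone C15/C16/C17, methyls C18–C20). The SMILES is read as (1S,3R,4R,7E,12S,13R,14R) with a cis-fused lactone, a trans epoxide, and the 12-Me/13-O/14-O triad all syn. The TBS group in 9 is a protecting group.

## Retrosynthetic overview

1. 20 ⇐ ring-closing metathesis at C7=C8 of the acyclic epoxy acetate 19 (14-membered ring, formed last).
2. 19 ⇐ acetylation and Shi epoxidation (C3–C4 oxirane) of hydroxy-lactone 17.
3. 17 ⇐ indium Barbier allylation/lactonisation forming C1–C14 and the γ-lactone, joining bromo-ester 8 (C1–C7, C15–C18) with α-hydroxy aldehyde 16 (C8–C14, C19, C20).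
4. 8 ⇐ hex-1-en-5-yne, ethylene oxide, methyl propiolate; 16 ⇐ TBSOCH2CHO, cis-2-butene (crotylboration sets C12/C13), methallyl chloride.
5. Ring order: γ-lactone → oxirane → 14-membered carbocycle.

## Eastern fragment (C1–C7)

**Step 1**
Reactants: 1 hex-1-en-5-yne
Product: 2 (E)-1-iodo-2-methylhexa-1,5-diene
Conditions: AlMe3, Cp2ZrCl2 (cat.), CH2Cl2, 0 °C→rt; then I2, THF, −30→0 °C
Reagents that add atoms: trimethylaluminium, C[Al](C)C; iodine, II
Why: Negishi Zr-catalysed syn-carboalumination of the terminal alkyne (the alkene is inert) then iodinolysis with retention gives the E-vinyl iodide, which fixes the later C3=C4 geometry.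

**Step 2**
Reactants: 2; 3 ethylene oxide
Product: 4 (E)-4-methylocta-3,7-dien-1-ol
Conditions: t-BuLi (2.1 equiv), Et2O, −78 °C; then ethylene oxide, −78 °C→rt
Reagents that add atoms: none (3 is a reactant)
Why: I/Li exchange gives a configurationally stable alkenyllithium that opens the epoxide by SN2 with retention of olefin geometry.

**Step 3**
Reactants: 4
Product: 5 (E)-4-methylocta-3,7-dienal (used crude)
Conditions: Dess–Martin periodinane, NaHCO3, CH2Cl2, 0 °C
Reagents that add atoms: none
Why: buffered Dess–Martin oxidation gives the β,γ-unsaturated aldehyde without migration of the trisubstituted olefin into conjugation.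

**Step 4**
Reactants: 5; 6 methyl propiolate
Product: 7 methyl (5E)-3-hydroxy-6-methyl-2-methylidenedeca-5,9-dienoate (racemic carbinol, erased later)
Conditions: 6, DIBAL-H, NMO, THF, 0 °C; then 5, 0 °C→rt
Reagents that add atoms: none (6 is a reactant; DIBAL-H supplies only H)
Why: hydroalumination of the propiolate gives an α-(methoxycarbonyl)vinylalane that adds 1,2 to the aldehyde (vinylalumination, a base-free Morita–Baylis–Hillman equivalent), avoiding amine-induced isomerisation of 5.

**Step 5**
Reactants: 7
Product: 8 methyl (2Z,5E)-2-(bromomethyl)-6-methyldeca-2,5,9-trienoate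
Conditions: NBS, Me2S, CH2Cl2, 0 °C→rt
Reagents that add atoms: N-bromosuccinimide, BrN1C(=O)CCC1=O
Why: Corey–Kim-type activation and SN2′ delivery of bromide to the Baylis–Hillman alcohol gives the thermodynamic 2Z allylic bromide (chain cis to CH2Br).

## Western fragment (C8–C14)

**Step 6**
Reactants: 9 (tert-butyldimethylsilyloxy)acetaldehyde; 10 cis-2-butene
Product: 11 (2R,3S)-1-(tert-butyldimethylsilyloxy)-3-methylpent-4-en-2-ol
Conditions: 10, KOt-Bu, n-BuLi, THF, −78→−45 °C; (+)-Ipc2BOMe (from (−)-α-pinene), −78 °C; BF3·OEt2; then 9, −78 °C; NaOH, H2O2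
Reagents that add atoms: none (10 is a reactant)
Why: Brown crotylboration through a chair transition state, where the Z-crotyl unit gives the syn Me/OH pair and the Ipc ligands direct Re-face attack, sets C13 (R) and C12 (S).

**Step 7**
Reactants: 11
Product: 12 (2R,3S)-1,2-bis(tert-butyldimethylsilyloxy)-3-methylpent-4-ene
Conditions: TBSOTf, 2,6-lutidine, CH2Cl2, −78→0 °C
Reagents that add atoms: TBS triflate, CC(C)(C)[Si](C)(C)OS(=O)(=O)C(F)(F)F
Why: silylation masks the secondary alcohol for the borane/alkoxide step without touching the stereocentres.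

**Step 8**
Reactants: 12; 13 3-chloro-2-methylprop-1-ene (methallyl chloride)
Product: 14 (2R,3S)-1,2-bis(tert-butyldimethylsilyloxy)-3,7-dimethyloct-7-ene
Conditions: 9-BBN, THF, 0 °C→rt; then CuOAc (10 mol %), t-BuOK, 13, THF, rt→50 °C
Reagents that add atoms: none (13 is a reactant; 9-BBN supplies only H)
Why: anti-Markovnikov hydroboration of the vinyl group then Cu-catalysed allyl–alkyl coupling of the B-alkyl-9-BBN; methallyl is symmetric, so SN2 and SN2′ give the same product.

**Step 9**
Reactants: 14
Product: 15 (2R,3S)-3,7-dimethyloct-7-ene-1,2-diol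
Conditions: TBAF, THF, 0 °C→rt
Reagents that add atoms: none
Why: fluoride cleaves both silyl ethers in one operation.

**Step 10**
Reactants: 15
Product: 16 (2R,3S)-2-hydroxy-3,7-dimethyloct-7-enal (isolated as its hemiacetal dimer, used at once)
Conditions: TEMPO (cat.), PhI(OAc)2, CH2Cl2, rt
Reagents that add atoms: none
Why: oxoammonium oxidation is selective for the primary alcohol, and the neutral conditions leave the α-stereocentre intact.

## Fragment union and endgame

**Step 11** (key coupling)
Reactants: 8 (1.3 equiv); 16
Product: 17 (4S,5R)-5-[(1R,2S)-1-hydroxy-2,6-dimethylhept-6-en-1-yl]-3-methylidene-4-[(2E)-3-methylhepta-2,6-dien-1-yl]oxolan-2-one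
Conditions: In powder, THF/H2O (1:1), rt; then PPTS (cat.), CH2Cl2, rt
Reagents that add atoms: none
Why: indium-mediated Barbier allylation (γ-attack) on the In-chelated α-hydroxy aldehyde gives the 13,14-syn diol, the Z-bromide via a chair transition state gives the 14,1-syn relationship, and the γ-hydroxy ester closes to the cis-fused α-methylene-γ-lactone, setting C14 (R) and C1 (S).

**Step 12**
Reactants: 17
Product: 18 the C13 acetate of 17
Conditions: Ac2O, pyridine, DMAP (cat.), CH2Cl2, 0 °C
Reagents that add atoms: acetic anhydride, CC(=O)OC(C)=O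
Why: acylation of the only free hydroxyl installs the target acetate and removes the OH before the epoxide is introduced.

**Step 13**
Reactants: 18
Product: 19 the (3R,4R)-epoxide of 18, i.e. (1R,2S)-1-[(2R,3S)-3-{[(2R,3R)-3-(but-3-en-1-yl)-3-methyloxiran-2-yl]methyl}-4-methylidene-5-oxooxolan-2-yl]-2,6-dimethylhept-6-en-1-yl acetate
Conditions: D-fructose-derived Shi ketone (0.3 equiv), Oxone (1.2 equiv), K2CO3, Bu4NHSO4, MeCN/DMM/aq. borate buffer (pH ≈ 10), 0 °C
Reagents that add atoms: Oxone (KHSO5), [K+].[O-]S(=O)(=O)OO
Why: Shi asymmetric epoxidation via a spiro dioxirane transition state gives the (R,R)-epoxide of the E-trisubstituted olefin; this is the only electron-rich trisubstituted alkene, and the vinyl, isopropenyl and acrylate olefins react much more slowly (cf. limonene 1,2-selectivity).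

**Step 14**
Reactants: 19
Product: 20 eupalmerin acetate
Conditions: Grubbs II (15 mol %), toluene (1 mM), 80 °C
Reagents that add atoms: none
Why: ring-closing metathesis of the vinyl and isopropenyl termini (loss of ethylene) closes the 14-membered ring; the 7E geometry is expected only on thermodynamic grounds and is not guaranteed, while the electron-poor exo-methylene lactone is a poor metathesis partner.

## Compound list

1 | hex-1-en-5-yne | C#CCCC=C | starting material
2 | (E)-1-iodo-2-methylhexa-1,5-diene | I/C=C(\C)CCC=C | intermediate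
3 | ethylene oxide | C1CO1 | starting material
4 | (E)-4-methylocta-3,7-dien-1-ol | OCC/C=C(\C)CCC=C | intermediate
5 | (E)-4-methylocta-3,7-dienal | O=CC/C=C(\C)CCC=C | intermediate
6 | methyl propiolate | C#CC(=O)OC | starting material
7 | methyl (5E)-3-hydroxy-6-methyl-2-methylidenedeca-5,9-dienoate (racemic) | C=C(C(=O)OC)C(O)C/C=C(\C)CCC=C | intermediate
8 | methyl (2Z,5E)-2-(bromomethyl)-6-methyldeca-2,5,9-trienoate | BrC/C(C(=O)OC)=C\C/C=C(\C)CCC=C | intermediate
9 | (tert-butyldimethylsilyloxy)acetaldehyde | O=CCO[Si](C)(C)C(C)(C)C | starting material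
10 | cis-2-butene | C/C=C\C | starting material
11 | (2R,3S)-1-(TBS-oxy)-3-methylpent-4-en-2-ol | CC(C)(C)[Si](C)(C)OC[C@H](O)[C@@H](C)C=C | intermediate
12 | (2R,3S)-1,2-bis(TBS-oxy)-3-methylpent-4-ene | CC(C)(C)[Si](C)(C)OC[C@H](O[Si](C)(C)C(C)(C)C)[C@@H](C)C=C | intermediate
13 | 3-chloro-2-methylprop-1-ene | C=C(C)CCl | starting material
14 | (2R,3S)-1,2-bis(TBS-oxy)-3,7-dimethyloct-7-ene | CC(C)(C)[Si](C)(C)OC[C@H](O[Si](C)(C)C(C)(C)C)[C@@H](C)CCCC(C)=C | intermediate
15 | (2R,3S)-3,7-dimethyloct-7-ene-1,2-diol | OC[C@H](O)[C@@H](C)CCCC(C)=C | intermediate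
16 | (2R,3S)-2-hydroxy-3,7-dimethyloct-7-enal | O=C[C@H](O)[C@@H](C)CCCC(C)=C | intermediate
17 | hydroxy-lactone (name in Step 11) | C=C1C(=O)O[C@@H]([C@H](O)[C@@H](C)CCCC(C)=C)[C@H]1C/C=C(\C)CCC=C | intermediate
18 | C13 acetate of 17 | C=C1C(=O)O[C@@H]([C@H](OC(C)=O)[C@@H](C)CCCC(C)=C)[C@H]1C/C=C(\C)CCC=C | intermediate
19 | (3R,4R)-epoxy acetate, RCM precursor | C=C1C(=O)O[C@@H]([C@H](OC(C)=O)[C@@H](C)CCCC(C)=C)[C@H]1C[C@H]2O[C@]2(C)CCC=C | intermediate
20 | eupalmerin acetate | C=C1C(=O)O[C@H]2[C@H](OC(C)=O)[C@@H](C)CCC/C(C)=C/CC[C@@]3(C)O[C@@H]3C[C@@H]12 | target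

## Summary

**Total steps:** 14.
**Longest linear sequence:** 9 (steps 1–5 or 6–10, then 11–14), i.e. 64 % of the total.

**Steps most likely to fail, with fallbacks**

1. **Step 14 (RCM).** A trisubstituted olefin in a 14-membered ring may form as an E/Z mixture or oligomerise. Fallback: fix the geometry before ring closure. Make C7=C8 as an (E)-vinyl iodide by carboalumination–iodination of a C8 alkyne on the western half, join the halves at C6–C7 by Pd-catalysed sp2–sp3 coupling, and close the macrocycle by an intramolecular In- or CrCl2-mediated Barbier allylation/lactonisation at C1–C14.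

2. **Step 11 (Barbier union).** It depends on chelation control for the syn,syn outcome, on a fragile α-hydroxy aldehyde, and on γ- over δ-lactonisation. Fallback: reagent-controlled construction. Set C1 by a Johnson/Ireland–Claisen rearrangement that delivers an (E)-C13=C14 γ,δ-unsaturated ester, apply Sharpless asymmetric dihydroxylation (the syn diol lactonises to the same hydroxy-γ-lactone), then add the exo-methylene with Eschenmoser's salt.

3. **Step 13 (Shi epoxidation).** Over-oxidation of the isopropenyl group or base damage to the lactone/acetate is possible. Fallback: epoxidise at the fragment stage, on Baylis–Hillman adduct 7, where the only other olefins are a vinyl and an acrylate. Convert to the bromide via mesylate/LiBr and carry the epoxide through a non-acidic coupling and lactonisation (Zn, THF; then DBU).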